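**Retrosynthetic overview**

1. The target is released from its N-(2-nitrobenzenesulfonyl) derivative. That compound is cut at two bonds at once, C4–C4a (closing the nitrogen ring) and C5–C1' (the biaryl bond), by a ring-closing Catellani reaction with Suzuki termination between an acyclic aryl iodide/alkyl bromide and a naphthylboronic acid.
2. Enabling feature: in the benzene ring of the isoquinoline (ring A), the naphthyl-bearing C5 lies between C4a and C6–OMe. An iodide at C5 lets palladium/norbornene reach C4a–H, a site meta to both methoxy groups and closed to electrophilic cyclisation; C6–OMe blocks the second ortho site, and C5 then takes the naphthyl group.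
3. The acyclic precursor comes from 2,4-dimethoxybenzaldehyde (C5 iodination), L-alaninol (source of C3 and its (S) configuration), 2-nitrobenzenesulfonyl chloride and an Appel bromination.
4. The naphthylboronic acid comes from 2-bromo-5-methoxybenzaldehyde by Stobbe condensation and Friedel–Crafts benzannulation; the bromine blocks the wrong ortho position and later becomes boron.
5. Order of ring formation: second naphthalene ring (step 2), then the nitrogen ring of the tetrahydroisoquinoline (step 12), in the same operation as the biaryl bond.

Key step: step 12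

Assumption: the SMILES fixes only C3 as (S) and gives no descriptor for the biaryl axis, so the axis is left uncontrolled and the compound is made as the (3S) material whatever the rotamer population about C5–C1'.

**Route**

Step 1
Reactants: 1 2-bromo-5-methoxybenzaldehyde; 2 diethyl succinate
Product: 3 (3E)-4-(2-bromo-5-methoxyphenyl)-3-(ethoxycarbonyl)but-3-enoic acid
Conditions: KOt-Bu, t-BuOH, reflux; then aq. HCl
Reagents that add atoms: none
Why: Stobbe condensation, in which the succinate enolate adds to the aldehyde, the alkoxide lactonises onto the distal ester and base-induced opening of the paraconate should give the half-ester with the aryl group cis to the CH2CO2H arm ((E) isomer), the geometry needed for the next ring closure.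

Step 2
Reactants: 3 (3E)-4-(2-bromo-5-methoxyphenyl)-3-(ethoxycarbonyl)but-3-enoic acid
Product: 4 ethyl 4-acetoxy-8-bromo-5-methoxynaphthalene-2-carboxylate
Conditions: Ac2O, NaOAc, reflux
Reagents that add atoms: acetic anhydride, CC(=O)OC(C)=O
Why: The mixed anhydride of the acid should acylate the aryl ring intramolecularly at the only free position ortho to the alkenyl carbon (activated by the adjacent methoxy group, the other ortho site being blocked by bromine), after which the keto tautomer enolises to the naphthol and is acetylated in situ (Friedel–Crafts benzannulation of a Stobbe half-ester).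

Step 3
Reactants: 4 ethyl 4-acetoxy-8-bromo-5-methoxynaphthalene-2-carboxylate
Product: 6 ethyl 8-bromo-4,5-dimethoxynaphthalene-2-carboxylate, via sodium naphtholate 5 (not isolated)
Conditions: NaOEt (1.1 equiv), EtOH, 0 °C to rt; then MeI, DMF, rt
Reagents that add atoms: iodomethane, CI
Why: Ethoxide should cleave the aryl acetate by transesterification (ethanol keeps the ethyl ester unchanged) and the naphtholate is then O-methylated by MeI in a Williamson ether synthesis.

Step 4
Reactants: 6 ethyl 8-bromo-4,5-dimethoxynaphthalene-2-carboxylate
Product: 7 (8-bromo-4,5-dimethoxynaphthalen-2-yl)methanol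
Conditions: i-Bu2AlH (2.5 equiv), CH2Cl2, −78 to 0 °C; aq. potassium sodium tartrate (KNaC4H4O6) work-up
Reagents that add atoms: none
Why: i-Bu2AlH should reduce the ester to the primary benzylic alcohol at low temperature, conditions under which the aryl bromide and the aryl ethers are inert.

Step 5
Reactants: 7 (8-bromo-4,5-dimethoxynaphthalen-2-yl)methanol
Product: 8 1-bromo-7-(bromomethyl)-4,5-dimethoxynaphthalene
Conditions: PBr3 (0.4 equiv), CH2Cl2, 0 °C
Reagents that add atoms: phosphorus tribromide, BrP(Br)Br
Why: PBr3 should convert the primary benzylic alcohol into the bromide by SN2 displacement of the intermediate phosphite ester.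

Step 6
Reactants: 8 1-bromo-7-(bromomethyl)-4,5-dimethoxynaphthalene
Product: 9 1-bromo-4,5-dimethoxy-7-methylnaphthalene
Conditions: LiBHEt3 (1.2 equiv), THF, 0 °C
Reagents that add atoms: none
Why: LiBHEt3 should deliver hydride in an SN2 displacement of the benzylic bromide, which is far faster than any reduction of the aryl bromide at 0 °C.

Step 7
Reactants: 9 1-bromo-4,5-dimethoxy-7-methylnaphthalene
Product: 11 (4,5-dimethoxy-7-methylnaphthalen-1-yl)boronic acid, via aryllithium 10 (not isolated)
Conditions: n-BuLi, THF, −78 °C; B(Oi-Pr)3, −78 °C to rt; then dilute aq. HCl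
Reagents that add atoms: triisopropyl borate, CC(C)OB(OC(C)C)OC(C)C; water, O
Why: Bromine–lithium exchange at −78 °C should place lithium regiospecifically at C1, the aryllithium is trapped by the borate ester, and mild acidic hydrolysis frees the boronic acid.

Step 8
Reactants: 12 2,4-dimethoxybenzaldehyde
Product: 13 5-iodo-2,4-dimethoxybenzaldehyde
Conditions: N-iodosuccinimide, TFA (cat.), MeCN, rt
Reagents that add atoms: N-iodosuccinimide, O=C1CCC(=O)N1I
Why: Electrophilic aromatic iodination should occur at C5, para to the 2-methoxy and ortho to the 4-methoxy group, because C3 is flanked by two methoxy groups and C6 is meta to both and ortho to the formyl group.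

Step 9
Reactants: 13 5-iodo-2,4-dimethoxybenzaldehyde; 14 (S)-2-aminopropan-1-ol (L-alaninol)
Product: 16 (2S)-2-[(5-iodo-2,4-dimethoxybenzyl)amino]propan-1-ol, via imine 15 (not isolated)
Conditions: MeOH, rt; then NaBH4, 0 °C
Reagents that add atoms: none
Why: Reductive amination (condensation to the imine, then hydride reduction) should proceed without touching the stereocentre of L-alaninol, and the aryl iodide is inert to NaBH4.

Step 10
Reactants: 16 (2S)-2-[(5-iodo-2,4-dimethoxybenzyl)amino]propan-1-ol
Product: 17 N-[(2S)-1-hydroxypropan-2-yl]-N-(5-iodo-2,4-dimethoxybenzyl)-2-nitrobenzenesulfonamide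
Conditions: 2-nitrobenzenesulfonyl chloride (1.05 equiv), Et3N, CH2Cl2, 0 °C
Reagents that add atoms: 2-nitrobenzenesulfonyl chloride, O=S(=O)(Cl)c1ccccc1[N+](=O)[O-]
Why: Chemoselective N-sulfonylation is expected because the secondary amine is more nucleophilic than the primary alcohol at 0 °C; the sulfonyl group removes nitrogen basicity and nucleophilicity for the next two steps and is cleavable by thiolate.

Step 11
Reactants: 17 N-[(2S)-1-hydroxypropan-2-yl]-N-(5-iodo-2,4-dimethoxybenzyl)-2-nitrobenzenesulfonamide
Product: 18 N-[(2S)-1-bromopropan-2-yl]-N-(5-iodo-2,4-dimethoxybenzyl)-2-nitrobenzenesulfonamide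
Conditions: CBr4, PPh3, CH2Cl2, 0 °C to rt
Reagents that add atoms: carbon tetrabromide, BrC(Br)(Br)Br
Why: Appel reaction, in which bromide displaces the oxyphosphonium group by SN2 at the primary carbon, so no bond to the adjacent stereocentre is broken and the non-nucleophilic sulfonamide nitrogen cannot form an aziridinium ion.

Step 12
Reactants: 18 N-[(2S)-1-bromopropan-2-yl]-N-(5-iodo-2,4-dimethoxybenzyl)-2-nitrobenzenesulfonamide; 11 (4,5-dimethoxy-7-methylnaphthalen-1-yl)boronic acid
Product: 19 (3S)-5-(4,5-dimethoxy-7-methylnaphthalen-1-yl)-6,8-dimethoxy-3-methyl-2-(2-nitrobenzenesulfonyl)-1,2,3,4-tetrahydroisoquinoline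
Conditions: Pd(OAc)2 (10 mol %), P(2-furyl)3 (22 mol %), norbornene (3 equiv), Cs2CO3 (4 equiv), MeCN/H2O (20:1), 85 °C, 0.01 M in 18, 11 (1.5 equiv) added slowly
Reagents that add atoms: none
Why: Zerovalent palladium should insert into the C5–I bond, norbornene is carbopalladated, and the norbornylpalladium species metalates C4a–H to a five-membered aryl–norbornyl palladacycle of divalent palladium; this attacks the tethered primary C–Br in SN2 fashion to give a tetravalent palladium intermediate whose C(sp2)–C(sp3) reductive elimination forges C4–C4a, after which the doubly ortho-substituted arene expels norbornene by β-carbon elimination and the C5–palladium bond is intercepted by boronic acid 11 (transmetalation, reductive elimination). The closest known reaction type is the Catellani reaction in two established variants, ring-closing ortho-alkylation by an alkyl halide tethered meta to the iodide and ipso termination by Suzuki–Miyaura coupling. The nitrogen ring closes by intramolecular aryl C–H alkylation, a formal 6-exo-tet displacement of bromide that passes through a seven-membered palladacycle of tetravalent palladium and gives the six-membered ring on reductive elimination. No new stereogenic carbon is created: displacement occurs at the CH2 next to C3, so the (S) configuration from L-alaninol is carried through unchanged, and the new biaryl axis is left uncontrolled in line with the assumption. The step needs C–H functionalisation at C4a only, ring closure before biaryl coupling, and intra- over intermolecular alkylation; the first is secured by the C5 iodide with C6–OMe blocking the other ortho site, the second by norbornene insertion being faster than transmetalation for an ortho-substituted aryl–palladium iodide together with slow addition of 11, and the third by dilution and the six-membered ring size.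

Step 13
Reactants: 19 (3S)-5-(4,5-dimethoxy-7-methylnaphthalen-1-yl)-6,8-dimethoxy-3-methyl-2-(2-nitrobenzenesulfonyl)-1,2,3,4-tetrahydroisoquinoline
Product: 20 (3S)-5-(4,5-dimethoxy-7-methylnaphthalen-1-yl)-6,8-dimethoxy-3-methyl-1,2,3,4-tetrahydroisoquinoline
Conditions: PhSH, K2CO3, DMF, rt
Reagents that add atoms: none
Why: Thiolate should add to the 2-nitrophenyl ring (nucleophilic aromatic substitution via a Meisenheimer complex), the sulfonyl group is expelled with loss of SO2, and the secondary amine is released under conditions that leave the aryl ethers, the biaryl and C3 untouched.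

**Compound list**

1 | 2-bromo-5-methoxybenzaldehyde | COc1ccc(Br)c(C=O)c1 | starting material
2 | diethyl succinate | CCOC(=O)CCC(=O)OCC | starting material
3 | (3E)-4-(2-bromo-5-methoxyphenyl)-3-(ethoxycarbonyl)but-3-enoic acid | CCOC(=O)/C(CC(=O)O)=C/c1cc(OC)ccc1Br | intermediate
4 | ethyl 4-acetoxy-8-bromo-5-methoxynaphthalene-2-carboxylate | CCOC(=O)c1cc(OC(C)=O)c2c(OC)ccc(Br)c2c1 | intermediate
5 | sodium salt of ethyl 8-bromo-4-hydroxy-5-methoxynaphthalene-2-carboxylate (sodium naphtholate) | CCOC(=O)c1cc([O-])c2c(OC)ccc(Br)c2c1.[Na+] | intermediate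
6 | ethyl 8-bromo-4,5-dimethoxynaphthalene-2-carboxylate | CCOC(=O)c1cc(OC)c2c(OC)ccc(Br)c2c1 | intermediate
7 | (8-bromo-4,5-dimethoxynaphthalen-2-yl)methanol | OCc1cc(OC)c2c(OC)ccc(Br)c2c1 | intermediate
8 | 1-bromo-7-(bromomethyl)-4,5-dimethoxynaphthalene | BrCc1cc(OC)c2c(OC)ccc(Br)c2c1 | intermediate
9 | 1-bromo-4,5-dimethoxy-7-methylnaphthalene | Cc1cc(OC)c2c(OC)ccc(Br)c2c1 | intermediate
10 | (4,5-dimethoxy-7-methylnaphthalen-1-yl)lithium (aryllithium) | [Li]c1ccc(OC)c2c(OC)cc(C)cc12 | intermediate
11 | (4,5-dimethoxy-7-methylnaphthalen-1-yl)boronic acid | OB(O)c1ccc(OC)c2c(OC)cc(C)cc12 | intermediate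
12 | 2,4-dimethoxybenzaldehyde | COc1ccc(C=O)c(OC)c1 | starting material
13 | 5-iodo-2,4-dimethoxybenzaldehyde | COc1cc(OC)c(C=O)cc1I | intermediate
14 | (S)-2-aminopropan-1-ol (L-alaninol) | C[C@H](N)CO | starting material
15 | (2S)-2-{[(E)-(5-iodo-2,4-dimethoxyphenyl)methylidene]amino}propan-1-ol (imine) | COc1cc(OC)c(/C=N/[C@@H](C)CO)cc1I | intermediate
16 | (2S)-2-[(5-iodo-2,4-dimethoxybenzyl)amino]propan-1-ol | COc1cc(OC)c(CN[C@@H](C)CO)cc1I | intermediate
17 | N-[(2S)-1-hydroxypropan-2-yl]-N-(5-iodo-2,4-dimethoxybenzyl)-2-nitrobenzenesulfonamide | COc1cc(OC)c(CN([C@@H](C)CO)S(=O)(=O)c2ccccc2[N+](=O)[O-])cc1I | intermediate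
18 | N-[(2S)-1-bromopropan-2-yl]-N-(5-iodo-2,4-dimethoxybenzyl)-2-nitrobenzenesulfonamide | COc1cc(OC)c(CN([C@@H](C)CBr)S(=O)(=O)c2ccccc2[N+](=O)[O-])cc1I | intermediate
19 | (3S)-5-(4,5-dimethoxy-7-methylnaphthalen-1-yl)-6,8-dimethoxy-3-methyl-2-(2-nitrobenzenesulfonyl)-1,2,3,4-tetrahydroisoquinoline | COc1cc(OC)c(-c2ccc(OC)c3c(OC)cc(C)cc23)c2c1CN(S(=O)(=O)c1ccccc1[N+](=O)[O-])[C@@H](C)C2 | intermediate
20 | (3S)-5-(4,5-dimethoxy-7-methylnaphthalen-1-yl)-6,8-dimethoxy-3-methyl-1,2,3,4-tetrahydroisoquinoline | COc1cc(OC)c(-c2ccc(OC)c3c(OC)cc(C)cc23)c2c1CN[C@@H](C)C2 | target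

**Step count and risks**

Total step count: 13. Longest linear sequence: 9 steps (steps 1–7, then 12 and 13); the other branch is steps 8–11.

Steps most likely to fail:

Step 12. Three processes could erode the one-pot double bond formation. The aryl–palladium iodide may undergo Suzuki coupling with 11 before norbornene insertion and ring closure. The aryl–norbornyl palladacycle may collapse by reductive elimination if alkylation by the β-branched bromide is slow. Base may also cause loss of HBr from the bromide. The fallback separates the two bond formations and sets out from 18. The same ring-closing Catellani alkylation is run without boronic acid and with HCO2Na as hydride source (Pd(OAc)2, P(2-furyl)3, norbornene, Cs2CO3, DMF, 90 °C), an ipso-hydride termination. This should give (3S)-6,8-dimethoxy-3-methyl-2-(2-nitrobenzenesulfonyl)-1,2,3,4-tetrahydroisoquinoline F1. N-Bromosuccinimide in MeCN at 0 °C should then brominate C5 (para to the C8 methoxy and ortho to the C6 methoxy group, whereas C7 lies between two methoxy groups) to give (3S)-5-bromo-6,8-dimethoxy-3-methyl-2-(2-nitrobenzenesulfonyl)-1,2,3,4-tetrahydroisoquinoline F2. Suzuki–Miyaura coupling of F2 with 11 (Pd(OAc)2, SPhos, K3PO4, toluene/H2O, 100 °C) comes back to the route at 19.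

Step 10. O-Sulfonylation of the primary alcohol may compete with sulfonylation of the hindered, α-branched secondary amine, and the sulfonate ester could then be displaced intramolecularly by nitrogen. The fallback reverses the order of N-substitution and sets out from 13 and 14. Sulfonylation of the unhindered primary amine of 14 (2-nitrobenzenesulfonyl chloride, Et3N, CH2Cl2, 0 °C) should give N-[(2S)-1-hydroxypropan-2-yl]-2-nitrobenzenesulfonamide F3. Reduction of 13 with NaBH4 in MeOH should give (5-iodo-2,4-dimethoxyphenyl)methanol F4, and SOCl2 in CH2Cl2 converts it into 1-(chloromethyl)-5-iodo-2,4-dimethoxybenzene F5. Alkylation of F3 with F5 at the acidic sulfonamide N–H (K2CO3, DMF, rt) comes back to the route at 17.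

Step 7. The electron-rich naphthyl–boron bond may be lost by protodeboronation during acidic hydrolysis, on storage, or later under the hot basic conditions of step 12; the aryllithium may also be alkylated by the butyl bromide formed in the exchange. The fallback avoids the organolithium and the free boronic acid and sets out from 9. Miyaura borylation (PdCl2(dppf), bis(pinacolato)diboron, KOAc, dioxane, 90 °C) should give 2-(4,5-dimethoxy-7-methylnaphthalen-1-yl)-4,4,5,5-tetramethyl-1,3,2-dioxaborolane F6, a more robust boron partner that can be purified by chromatography. F6 enters step 12 in place of 11 and comes back to the route at 19.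

**Further compounds**

F1 | step 12 | (3S)-6,8-dimethoxy-3-methyl-2-(2-nitrobenzenesulfonyl)-1,2,3,4-tetrahydroisoquinoline | COc1cc(OC)cc2c1CN(S(=O)(=O)c1ccccc1[N+](=O)[O-])[C@@H](C)C2
F2 | step 12 | (3S)-5-bromo-6,8-dimethoxy-3-methyl-2-(2-nitrobenzenesulfonyl)-1,2,3,4-tetrahydroisoquinoline | COc1cc(OC)c(Br)c2c1CN(S(=O)(=O)c1ccccc1[N+](=O)[O-])[C@@H](C)C2
F3 | step 10 | N-[(2S)-1-hydroxypropan-2-yl]-2-nitrobenzenesulfonamide | O=S(=O)(N[C@@H](C)CO)c1ccccc1[N+](=O)[O-]
F4 | step 10 | (5-iodo-2,4-dimethoxyphenyl)methanol | COc1cc(OC)c(CO)cc1I
F5 | step 10 | 1-(chloromethyl)-5-iodo-2,4-dimethoxybenzene | COc1cc(OC)c(CCl)cc1I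
F6 | step 7 | 2-(4,5-dimethoxy-7-methylnaphthalen-1-yl)-4,4,5,5-tetramethyl-1,3,2-dioxaborolane | Cc1cc(OC)c2c(OC)ccc(B3OC(C)(C)C(C)(C)O3)c2c1
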